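Start with a subtraction. In the dawn run, which is the flask you are asked about followed so far, whatever is neither product nor solid substrate must be dissolved starting material, S, or sit on a catalyst charged at 0.12 mol%.

in all of them: free catalyst 0.12 mol%
- dawn: solid substrate 20 mM; temperature 25 °C; the very flask that is asked about, followed so far
- autumn: solid substrate 10 mM; temperature 10 °C; run made earlier
- flask: solid substrate 20 mM; temperature 25 °C; time 30 min

- dawn (time / min: product / %, solid substrate / %): 3.00: 7.7, 88.2; 8.00: 10.0, 83.6; 15.0: 11.1, 85.0; 25.0: 10.5, 84.0
- autumn (time / min: product / %, solid substrate / %): 3.00: 2.3, 83.7; 6.00: 11.6, 77.7; 10.0: 18.8, 70.3; 12.0: 19.9, 67.6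

(standard deviation of a reading: 1 percentage point)

- solid, in amounts per volume of the solution: solid substrate
- product taken out counts as made
- steps that have been proposed: starting material + free catalyst <-> catalyst intermediate A; catalyst intermediate A <-> catalyst intermediate B; catalyst intermediate B <-> free catalyst + product; solid substrate <-> starting material
- at the start none of the solid substrate is in solution
- additions bring no volume worth counting

- east: change nothing and wait 15 min more
- south-west: at 30 min take out 90% of the product then present, then wait 15 min
- south: at 30 min add free catalyst, 50.0% of the amount charged, then wait 15 min
- north-west: at 30 min raise the temperature by 15 K, then wait 15 min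

- product, in percent of the solid substrate first charged, at 30 min
- the option that brings most further product ("none" if no option brings more than 2 percentage points) (east / south-west / south / north-west / none)
- product present, with what was taken out counted in, in percent of the solid substrate first charged, after south
- product present, with what was taken out counted in, in percent of the solid substrate first charged, after north-west

Over the last 3 dawn readings, product averages 10.5%, with a scatter of the mean near 0.58 percentage points. The subtraction puts S at about 1.05 mM. In concentration, product stands at 2.11 mM. Call this the ceiling, the product concentration at which a flask with solid left stops at this temperature and loading. The ratio of product to S reads 2.01.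

But is this a ceiling, or a dead catalyst? The loadings match, so percent product compares turnovers, and the autumn flask has made about twice as many as the dawn flask. A fixed turnover count therefore cannot be the stop, unless the cold spares the catalyst. I take the plateau as thermodynamic control, not kinetic.

A second doubt is that the autumn flask, on half the charge, has reached 1.99 mM and may still be rising. That reading therefore gives me no ceiling for the autumn flask, and I leave open what 15 K of heating does.

Now put the first answer back in. At 30 min I expect the flask to hold 10.5%, so waiting should gain nothing, and added catalyst should leave the ceiling where it is. Take out 90% of the product, though, and the flask should climb back to the ceiling, a gain of 9.5 points. Is there time? The first dawn reading gives a time constant of 2.28 min, far shorter than 15 min. Is there solid? The last dawn reading shows 84.0% of solid substrate, more than the gain needs.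

The forecast says 10.7%, south-west, 10.8% after south and 10.3% after north-west, and of the last it writes “Heating shifts things only slightly, perhaps downward.” There I differ: I leave heating open.

The flask gives 9.74%, against 10.5% from the ceiling. The best option is south-west, bringing 8.7 points against the reckoned 9.5 points. South leaves 9.74%, but north-west gives 0.732%, far below the forecast's 10.3%.

    starting material + free catalyst ⇌ catalyst intermediate A (K = 160 M⁻¹, k = 3800 M⁻¹ s⁻¹, Ea = 22.0 kJ mol⁻¹, ΔH = 13.0 kJ mol⁻¹)
    catalyst intermediate A ⇌ catalyst intermediate B (K = 0.350, k = 11.0 s⁻¹, Ea = 54.0 kJ mol⁻¹, ΔH = −75.0 kJ mol⁻¹)
    catalyst intermediate B ⇌ free catalyst + product (K = 0.0290 M, k = 21.0 s⁻¹, Ea = 65.0 kJ mol⁻¹, ΔH = −72.0 kJ mol⁻¹)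
    solid substrate ⇌ starting material, rate k4*(cs4 - [starting material]) while solid is left; crystals form when [starting material] > cs4 (solubility = 1.20 mM, k = 0.0450 s⁻¹)
    (constants at 25 °C)

A flask charged with 12 mM of solid substrate takes the same reckoning: 2.11 mM over that charge gives 17.6%, and that flask holds 16.2% with 73.8% still solid.

The numbers in the tables stem from a simulated flask with made-up constants; scatter was added.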